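## The problem

Germacrane numbering is used throughout: ring C1–C10, C11–C13 the lactone unit on C7, C14 the ester carbon on C10, C15 the methyl on C4; α/β refer to the usual germacranolide drawing with H-7 α. Target 29 is a melampolide: a ten-membered carbocycle with a ring-cis C1=C10 enoate, a trans C4–C5 epoxide, a trans-fused α-methylene-γ-lactone on C6/C7, an 8β ester of (2S,3R)-2,3-epoxy-2-methylbutanoic acid and a free 9β hydroxyl. The hardest feature is the ring: end-to-end closure of a ten-membered ring holding one cis and one trans trisubstituted unit is disfavoured by entropy and transannular strain, and an open chain gives no grip on the cis enoate. Six contiguous stereocentres (C4–C9) must be related: C6/C7 can be set together, C4/C5 can follow from C6 by peripheral epoxidation of a 4E alkene, but C8 and C9 sit on a flexible ring where only outer-face attack or reagent control is available. The fragile groups are the α-methylene lactone (Michael acceptor), the glycidic ester, the 1(10),4-diene (transannular cyclisation under acid) and the 8-acyloxy-9-hydroxy pair, which can scramble by acyl migration, so the acyl group must be on O8 before O9 is a free hydroxyl. The feature that opens the problem: C9 (oxygen-bearing) and C4 lie 1,6 across the ring, and the array O–C9–C8 / C7–C6 / C5=C4 (E) is the product pattern of an oxy-Cope rearrangement. In that rearrangement, bond C4–C9 of a cyclohexene (C9, C10, C1, C2, C3, C4) is exchanged for bond C6–C7; the cis C1=C10 bond lies inside that six-membered ring, and C6 (oxygen) and C7 (carbon branch) are the two termini that join.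

## Retrosynthesis

**Epoxide last (29 ⇒ 28).** The two C–O bonds of the 4,5-epoxide are cut first. The 4E alkene of 28 is the only electron-rich alkene (the other two are conjugated to carbonyls), so a peracid should be chemoselective. This leaves the acid-sensitive epoxide out of every earlier step. The forward reaction must attack the outer face of the trans alkene, syn to O6.

**C10–C14 and C9–H (28 ⇒ 27 ⇒ 26).** The ester carbon is cut from C10 and replaced by iodine, then the C9 carbinol is taken back to a ketone. The alternative, an ester on C10 beside a C9 ketone, would be an alkylidene β-keto ester, prone to conjugate reduction. With iodine as placeholder, 26 is an ordinary 2-iodoenone, a good substrate for reagent-controlled CBS reduction, and 27 is a vinyl iodide ready for methoxycarbonylation with retention of the ring-cis geometry.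

**Lactone C12–O6 (26 ⇒ 23 ⇒ 22).** The lactone is opened to a 1,4-diol carried as two silyl ethers in 22. Oxidative lactonisation needs no base or carbanion, unlike a late α-methylenation. It is placed while C9 is still a ketone, so that C6–OH is the only hydroxyl that can capture the C12 aldehyde.

**O8–acyl bond with inversion (22 ⇒ 17 + 20).** The ester C–O bond at C8 is cut so that the carboxylate of 20 displaces an activated 8α oxygen. This is preferred to acylation of an 8,9-diol, which would need selective acylation of one of two similar secondary hydroxyls. The forward step must give clean inversion at a carbon activated by the neighbouring ketone.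

**Key disconnection (17 ⇒ 14).** Bond C6–C7 is cut and bond C4–C9 is formed, with removal of the C8 hydroxyl: the ten-membered hydroxy ketone 17 becomes the monocyclic cyclohexenol 14. This removes the medium ring, two stereocentres (C6, C7) and the trans alkene at once; 14 has only two stereocentres, and its ring already holds the cis C1=C10 bond. The forward reaction must proceed through the single chair open to a trans-1,2-dialkenyl system, and the enolate must be hydroxylated in the same flask.

**C8–C9 (14 ⇒ 7 + 11).** The tertiary carbinol is cut between C9 and the dienyl carbon, giving iodoenone 7 and dienylstannane 11 (a masked dienyl anion). The forward addition must be 1,2, must not exchange the iodine, and must place the dienyl group trans to the silyloxyvinyl group.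

**Building blocks (7 ⇒ 6 ⇒ 5 ⇒ 4 ⇒ 3 ⇒ 2 ⇒ 1; 11 ⇒ 9 + 10, 9 ⇒ 8; 20 ⇒ 19 ⇒ 18).** The enol ether of 7 is the enol silane of aldehyde 6, which comes from the allyl group of 5. The iodoenone comes from ketone 3 by dehydrogenation (4) and α-iodination (5). The quaternary centre of 3 is the only stereocentre that must be bought with a chiral catalyst in the carbocyclic series: decarboxylative asymmetric allylation of racemic β-keto ester 2, made from 1. Stannane 11 is a Stille product of bromide 9 (from 8) and distannane 10. Acid 20 comes from tiglyl alcohol 18 by asymmetric epoxidation (19) and oxidation.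

## Roads not taken

**Alternative 1:** (the most obvious) Cut C6–C7 and the lactone C–O bond in an open chain: intramolecular Nozaki–Hiyama–Kishi/Barbier allylation of the seco enal–allylic bromide A1 with CrCl2, then lactonisation to the macrocyclic lactone A2. The chosen plan is better for three reasons:
- A1 is a fifteen-carbon chain that must already carry C8, C9, a stereodefined enoate, an E enal and an allylic bromide, which means a long linear run-up.
- The key step is an end-to-end ten-membered closure, with its entropy cost and risk of oligomers.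
- C6/C7 would be controlled only by remote C8 through a floppy transition state.

The oxy-Cope draws the ring from an existing six-membered ring and fixes C6/C7 by alkene geometry.

**Alternative 2:** Cut C9–C10: intramolecular Nozaki–Hiyama–Kishi vinylation of the iodoenoate aldehyde A3 (lactone and C8 already in place) to give the carbinol A4. Three weaknesses:
- The ring is again closed end to end.
- An alkenylchromium species that carries an ester on the metal-bearing carbon is a poor nucleophile.
- C9 would form next to an epimerisable α-oxygenated aldehyde with no reliable control, in the presence of an α-methylene lactone that CrCl2 can reduce.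

In the chosen plan C9 comes from a ketone and a chiral reagent.

**Alternative 3:** Cut the same C4–C9 bond by a Wharton–Grob fragmentation of the trans-decalin hydroxy mesylate A5, giving the cyclodecadienone A6. This also inherits the cis alkene and makes the 4E alkene and the C9 ketone. Its drawback is that C6–C7 must already exist: A5 needs a fully substituted cyclohexane (C5 equatorial mesylate, C6, C7, C8) plus two angular centres, seven stereocentres before the key step, and selective sulfonylation beside a tertiary alcohol. The oxy-Cope precursor 14 has two stereocentres, and the rearrangement itself makes C6–C7 and both of its stereocentres.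

Key step: step 10

Remark on the chemistry: the acyl group of 29, (2S,3R)-2,3-dimethyloxirane-2-carboxylate, has its two methyl groups cis and is therefore derived from tiglyl (not angelyl) alcohol; compounds 1, 8, 10 and 18 are taken as commercial.

## Steps

Step 1
Reactants: 1 allyl 2-oxocyclohexane-1-carboxylate
Product: 2 allyl 1-methyl-2-oxocyclohexane-1-carboxylate (racemic)
Conditions: MeI, K2CO3, acetone, 50 °C
Reagents that add atoms: iodomethane, CI
Why: C-alkylation of the β-keto ester enolate at its only acidic carbon; the racemic centre is erased in step 2.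

Step 2
Reactants: 2 allyl 1-methyl-2-oxocyclohexane-1-carboxylate
Product: 3 (S)-2-allyl-2-methylcyclohexan-1-one
Conditions: Pd2(dba)3 (cat.), (S)-t-Bu-PHOX (cat.), THF, 25 °C
Reagents that add atoms: none
Why: Decarboxylative asymmetric Tsuji allylation: ionisation and loss of CO2 give an achiral enolate and a π-allyl palladium fragment, so both enantiomers of 2 converge; the (S)-PHOX ligand should direct allylation to one enolate face and set the quaternary centre (C4 of the target) as S.

Step 3
Reactants: 3 (S)-2-allyl-2-methylcyclohexan-1-one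
Product: 4 (S)-6-allyl-6-methylcyclohex-2-en-1-one
Conditions: IBX, DMSO, 70 °C
Reagents that add atoms: none
Why: IBX dehydrogenation of a ketone to the enone; only the CH2 side can enolise because the other α-carbon is quaternary, and the stereocentre is untouched.

Step 4
Reactants: 4 (S)-6-allyl-6-methylcyclohex-2-en-1-one
Product: 5 (S)-6-allyl-2-iodo-6-methylcyclohex-2-en-1-one
Conditions: I2, pyridine, CH2Cl2, 0 → 25 °C
Reagents that add atoms: iodine, II
Why: α-Iodination of an enone by conjugate addition of pyridine, iodination of the enolate and elimination (Baylis–Hillman-type sequence); the iodine marks C10 for the later ester carbon and the isolated allyl group is inert.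

Step 5
Reactants: 5 (S)-6-allyl-2-iodo-6-methylcyclohex-2-en-1-one
Product: 6 2-[(1S)-3-iodo-1-methyl-2-oxocyclohex-3-en-1-yl]acetaldehyde
Conditions: OsO4 (cat.), NaIO4, 2,6-lutidine, dioxane/H2O, 25 °C
Reagents that add atoms: osmium tetroxide, O=[Os](=O)(=O)=O; sodium periodate, [Na+].[O-]I(=O)(=O)=O
Why: Lemieux–Johnson cleavage; the electron-rich terminal alkene is dihydroxylated much faster than the electron-poor, hindered iodoenone.

Step 6
Reactants: 6 2-[(1S)-3-iodo-1-methyl-2-oxocyclohex-3-en-1-yl]acetaldehyde
Product: 7 (6S)-6-[(E)-2-(tert-butyldimethylsilyloxy)ethenyl]-2-iodo-6-methylcyclohex-2-en-1-one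
Conditions: TBSOTf, Et3N, CH2Cl2, −78 → 0 °C
Reagents that add atoms: tert-butyldimethylsilyl triflate, CC(C)(C)[Si](C)(C)OS(=O)(=O)C(F)(F)F
Why: Soft enolisation and O-silylation of the aldehyde (the ketone has no α-hydrogen); the E enol ether is expected because the Z isomer would place the silyloxy group cis to the quaternary carbon.

Step 7
Reactants: 8 2-bromoprop-2-en-1-ol
Product: 9 (2-bromoprop-2-en-1-yloxy)(tert-butyl)dimethylsilane
Conditions: TBSCl, imidazole, CH2Cl2, 25 °C
Reagents that add atoms: tert-butyldimethylsilyl chloride, CC(C)(C)[Si](C)(C)Cl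
Why: Standard silylation of a primary alcohol.

Step 8
Reactants: 9 (2-bromoprop-2-en-1-yloxy)(tert-butyl)dimethylsilane; 10 (E)-1,2-bis(tributylstannyl)ethene (excess)
Product: 11 (E)-tributyl{3-[(tert-butyldimethylsilyloxy)methyl]buta-1,3-dien-1-yl}stannane
Conditions: Pd(PPh3)4 (cat.), toluene, 90 °C
Reagents that add atoms: none
Why: Stille coupling of a vinyl bromide with one end of the distannane (the excess limits double coupling); the E geometry of the stannylalkene is retained.

Step 9
Reactants: 11 (E)-tributyl{3-[(tert-butyldimethylsilyloxy)methyl]buta-1,3-dien-1-yl}stannane; 7 (6S)-6-[(E)-2-(tert-butyldimethylsilyloxy)ethenyl]-2-iodo-6-methylcyclohex-2-en-1-one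
Product: 14 (1R,6S)-1-{(1E)-3-[(tert-butyldimethylsilyloxy)methyl]buta-1,3-dien-1-yl}-6-[(E)-2-(tert-butyldimethylsilyloxy)ethenyl]-2-iodo-6-methylcyclohex-2-en-1-ol, via dienyllithium 12 (not isolated), via dienylcerium dichloride 13 (not isolated)
Conditions: n-BuLi, THF, −78 °C; CeCl3, −78 °C; then 7, −78 °C; aq. NH4Cl
Reagents that add atoms: none
Why: Tin–lithium exchange with retention, transmetalation to the organocerium reagent (suppresses iodine–metal exchange and 1,4-addition) and 1,2-addition to the hindered ketone. The sp2 substituent geminal to methyl should sit pseudo-axial (as phenyl does in 1-methyl-1-phenylcyclohexane), so axial attack anti to it places the dienyl group cis to methyl and trans to the silyloxyvinyl group (C9 of the target, here 1R); the minor epimer is removed by chromatography.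

Step 10
Reactants: 14 (1R,6S)-1-{(1E)-3-[(tert-butyldimethylsilyloxy)methyl]buta-1,3-dien-1-yl}-6-[(E)-2-(tert-butyldimethylsilyloxy)ethenyl]-2-iodo-6-methylcyclohex-2-en-1-ol
Product: 17 (4E)-6α,12-bis(tert-butyldimethylsilyloxy)-8α-hydroxy-10-iodo-14-norgermacra-1(10),4,11(13)-trien-9-one (ring-cis C1=C10; H-6β; H-7α), via potassium alkoxide 15 (not isolated), via potassium enolate 16 (not isolated)
Conditions: KN(SiMe3)2, 18-crown-6, THF, −78 → 25 °C; then 2-(phenylsulfonyl)-3-phenyloxaziridine, −78 °C; aq. NH4Cl
Reagents that add atoms: 2-(phenylsulfonyl)-3-phenyloxaziridine, O=S(=O)(c1ccccc1)N1OC1c1ccccc1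
Why: Deprotonation gives alkoxide 15, whose charge weakens C4–C9 and drives an anionic oxy-Cope ([3,3]-sigmatropic) shift in which C6–C7 forms between the termini of the silyloxyvinyl and dienyl groups while C4–C9 breaks, giving enolate 16; the closest known reaction type is the anionic oxy-Cope ring expansion of trans-1,2-dialkenylcyclohexanols to cyclodec-5-enones with in situ enolate hydroxylation by an N-sulfonyloxaziridine. The ten-membered ring is closed by four-atom ring expansion of the cyclohexene through a six-membered chair transition state, not by end-to-end cyclisation, so the ring-cis C1=C10 bond is inherited. Because the two alkenyl groups are trans, only the chair with both ring bonds (to C3 and C10) equatorial is accessible; it puts C15 axial and so gives the 4E alkene. C6 and C7 are set in that chair by the E geometry of both alkenes (silyloxy group and C11 unit equatorial, H-6 and H-7 axial), and their absolute sense is transferred from the C4 stereocentre, which is destroyed: the (6S) precursor should give H-6β/H-7α. C8 is set by attack of the oxaziridine on the exposed outer face of the ring E-enolate, anti to the C7–C6 ring bond, which should give the 8α alcohol (the epimer wanted for the inversion in step 13). The step needs the exocyclic [3,3] path to beat a boat-type shift through the ring alkene C1=C10 and a dissociative cleavage; the pre-organised diequatorial alkenyl groups and the lack of an anion-stabilising group on C4 secure this. The E enol ether keeps silicon remote from the alkoxide and so guards against silyl transfer.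

Step 11
Reactants: 18 (E)-2-methylbut-2-en-1-ol
Product: 19 [(2R,3R)-2,3-dimethyloxiran-2-yl]methanol
Conditions: Ti(OiPr)4 (cat.), D-(−)-diethyl tartrate, t-BuOOH, 4 Å molecular sieves, CH2Cl2, −20 °C
Reagents that add atoms: tert-butyl hydroperoxide, CC(C)(C)OO
Why: Sharpless asymmetric epoxidation; the D-tartrate delivers oxygen to the face that gives the (2R,3R) epoxy alcohol from an E-2,3-disubstituted allylic alcohol, and syn addition keeps the two methyl groups cis.

Step 12
Reactants: 19 [(2R,3R)-2,3-dimethyloxiran-2-yl]methanol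
Product: 20 (2S,3R)-2,3-dimethyloxirane-2-carboxylic acid
Conditions: RuCl3 hydrate (cat.), NaIO4, CCl4/MeCN/H2O, 25 °C
Reagents that add atoms: water, O
Why: RuO4 (formed in situ) oxidises the primary alcohol through the aldehyde hydrate to the acid without opening the epoxide; the C2 descriptor changes from R to S only through CIP priorities.

Step 13
Reactants: 17 (4E)-6α,12-bis(tert-butyldimethylsilyloxy)-8α-hydroxy-10-iodo-14-norgermacra-1(10),4,11(13)-trien-9-one; 20 (2S,3R)-2,3-dimethyloxirane-2-carboxylic acid
Product: 22 (4E)-6α,12-bis(tert-butyldimethylsilyloxy)-8β-[(2S,3R)-2,3-dimethyloxirane-2-carbonyloxy]-10-iodo-14-norgermacra-1(10),4,11(13)-trien-9-one, via alkoxyphosphonium carboxylate 21 (not isolated)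
Conditions: PPh3, DIAD, THF, 0 → 25 °C
Reagents that add atoms: none
Why: Mitsunobu esterification: the carboxylate displaces the oxyphosphonium group by SN2 with inversion at C8, a carbon activated by the adjacent carbonyl. This turns the 8α alcohol into the 8β ester and installs the side chain in one operation.

Step 14
Reactants: 22 (4E)-6α,12-bis(tert-butyldimethylsilyloxy)-8β-[(2S,3R)-2,3-dimethyloxirane-2-carbonyloxy]-10-iodo-14-norgermacra-1(10),4,11(13)-trien-9-one
Product: 23 (4E)-8β-[(2S,3R)-2,3-dimethyloxirane-2-carbonyloxy]-6α,12-dihydroxy-10-iodo-14-norgermacra-1(10),4,11(13)-trien-9-one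
Conditions: HF·pyridine, pyridine, THF, 0 → 25 °C
Reagents that add atoms: none
Why: Buffered fluoride desilylation of both silyl ethers; the electron-poor glycidic ester and the iodoenone should tolerate these conditions, and no base is present to move the acyl group.

Step 15
Reactants: 23 (4E)-8β-[(2S,3R)-2,3-dimethyloxirane-2-carbonyloxy]-6α,12-dihydroxy-10-iodo-14-norgermacra-1(10),4,11(13)-trien-9-one
Product: 26 (4E)-8β-[(2S,3R)-2,3-dimethyloxirane-2-carbonyloxy]-10-iodo-9-oxo-14-norgermacra-1(10),4,11(13)-trien-12,6α-olide, via hydroxy enal 24 (not isolated), via lactol 25 (not isolated)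
Conditions: TEMPO (cat.), PhI(OAc)2, CH2Cl2, 25 °C
Reagents that add atoms: none
Why: Oxidative lactonisation: the oxoammonium salt oxidises the primary allylic alcohol selectively, the aldehyde is captured by the C6 hydroxyl as a five-membered lactol and this is oxidised on to the lactone; with C9 still a ketone no other hydroxyl competes, and the trans ring fusion was fixed in step 10.

Step 16
Reactants: 26 (4E)-8β-[(2S,3R)-2,3-dimethyloxirane-2-carbonyloxy]-10-iodo-9-oxo-14-norgermacra-1(10),4,11(13)-trien-12,6α-olide
Product: 27 (4E)-8β-[(2S,3R)-2,3-dimethyloxirane-2-carbonyloxy]-9β-hydroxy-10-iodo-14-norgermacra-1(10),4,11(13)-trien-12,6α-olide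
Conditions: (R)-2-methyl-CBS-oxazaborolidine (0.5 equiv), catecholborane, toluene/CH2Cl2, −78 °C; then MeOH, pH 7 buffer
Reagents that add atoms: none
Why: Corey–Bakshi–Shibata reduction under reagent control: the α-iodoalkenyl side acts as the large group, so the (R)-catalyst should deliver hydride to the face that gives the 9β alcohol (9S here because iodine raises the priority of C10). The reduction is 1,2-selective and leaves the lactone and esters untouched.

Step 17
Reactants: 27 (4E)-8β-[(2S,3R)-2,3-dimethyloxirane-2-carbonyloxy]-9β-hydroxy-10-iodo-14-norgermacra-1(10),4,11(13)-trien-12,6α-olide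
Product: 28 methyl (4E)-8β-[(2S,3R)-2,3-dimethyloxirane-2-carbonyloxy]-9β-hydroxy-12-oxo-12,6α-epoxygermacra-1(10),4,11(13)-trien-14-oate (ring-cis C1=C10)
Conditions: PdCl2(PPh3)2 (cat.), CO (1 atm), MeOH, i-Pr2NEt, DMF, 40 °C
Reagents that add atoms: carbon monoxide, [C-]#[O+]; methanol, CO
Why: Palladium-catalysed methoxycarbonylation of a vinyl iodide (oxidative addition with retention, CO insertion, methanolysis); the ring-cis geometry is kept and the free allylic hydroxyl is tolerated.

Step 18
Reactants: 28 methyl (4E)-8β-[(2S,3R)-2,3-dimethyloxirane-2-carbonyloxy]-9β-hydroxy-12-oxo-12,6α-epoxygermacra-1(10),4,11(13)-trien-14-oate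
Product: 29 methyl (4R,5R,6S,7R,8S,9R)-8-[(2S,3R)-2,3-dimethyloxirane-2-carbonyloxy]-4,5-epoxy-9-hydroxy-12-oxo-12,6-epoxygermacra-1(10),11(13)-dien-14-oate (ring-cis C1=C10; CNP0262846.1)
Conditions: mCPBA, NaHCO3, CH2Cl2, 0 °C
Reagents that add atoms: 3-chloroperoxybenzoic acid, OOC(=O)c1cccc(Cl)c1
Why: Prilezhaev epoxidation: only the trisubstituted C4=C5 bond is electron-rich (the other two alkenes are conjugated to carbonyls). The peracid should attack the exposed outer face of the trans alkene in the conformer with H-6 eclipsing the double bond (A(1,3) strain with C15), that is syn to O6, giving the (4R,5R) epoxide.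

## Compound list

1 | allyl 2-oxocyclohexane-1-carboxylate | C=CCOC(=O)C1CCCCC1=O | starting material
2 | allyl 1-methyl-2-oxocyclohexane-1-carboxylate (racemic) | C=CCOC(=O)C1(C)CCCCC1=O | intermediate
3 | (S)-2-allyl-2-methylcyclohexan-1-one | O=C1CCCC[C@@]1(C)CC=C | intermediate
4 | (S)-6-allyl-6-methylcyclohex-2-en-1-one | O=C1C=CCC[C@@]1(C)CC=C | intermediate
5 | (S)-6-allyl-2-iodo-6-methylcyclohex-2-en-1-one | O=C1C(I)=CCC[C@@]1(C)CC=C | intermediate
6 | 2-[(1S)-3-iodo-1-methyl-2-oxocyclohex-3-en-1-yl]acetaldehyde | O=C1C(I)=CCC[C@@]1(C)CC=O | intermediate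
7 | (6S)-6-[(E)-2-(tert-butyldimethylsilyloxy)ethenyl]-2-iodo-6-methylcyclohex-2-en-1-one | O=C1C(I)=CCC[C@@]1(C)/C=C/O[Si](C)(C)C(C)(C)C | intermediate
8 | 2-bromoprop-2-en-1-ol | OCC(Br)=C | starting material
9 | (2-bromoprop-2-en-1-yloxy)(tert-butyl)dimethylsilane | C=C(Br)CO[Si](C)(C)C(C)(C)C | intermediate
10 | (E)-1,2-bis(tributylstannyl)ethene | CCCC[Sn](CCCC)(CCCC)/C=C/[Sn](CCCC)(CCCC)CCCC | starting material
11 | (E)-tributyl{3-[(tert-butyldimethylsilyloxy)methyl]buta-1,3-dien-1-yl}stannane | CCCC[Sn](CCCC)(CCCC)/C=C/C(=C)CO[Si](C)(C)C(C)(C)C | intermediate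
12 | (E)-{3-[(tert-butyldimethylsilyloxy)methyl]buta-1,3-dien-1-yl}lithium | [Li]/C=C/C(=C)CO[Si](C)(C)C(C)(C)C | intermediate
13 | (E)-{3-[(tert-butyldimethylsilyloxy)methyl]buta-1,3-dien-1-yl}cerium dichloride | Cl[Ce](Cl)/C=C/C(=C)CO[Si](C)(C)C(C)(C)C | intermediate
14 | (1R,6S)-1-{(1E)-3-[(tert-butyldimethylsilyloxy)methyl]buta-1,3-dien-1-yl}-6-[(E)-2-(tert-butyldimethylsilyloxy)ethenyl]-2-iodo-6-methylcyclohex-2-en-1-ol | IC1=CCC[C@@](C)(/C=C/O[Si](C)(C)C(C)(C)C)[C@]1(O)/C=C/C(=C)CO[Si](C)(C)C(C)(C)C | intermediate
15 | potassium alkoxide of 14 | IC1=CCC[C@@](C)(/C=C/O[Si](C)(C)C(C)(C)C)[C@]1([O-])/C=C/C(=C)CO[Si](C)(C)C(C)(C)C.[K+] | intermediate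
16 | potassium (4E,8Z)-enolate of the ring-expanded ketone (ring-cis C1=C10; 6α-OTBS; H-7α) | C/C1=C\[C@@H](O[Si](C)(C)C(C)(C)C)[C@H](C(=C)CO[Si](C)(C)C(C)(C)C)/C=C([O-])/C(I)=C\CC1.[K+] | intermediate
17 | (4E)-6α,12-bis(tert-butyldimethylsilyloxy)-8α-hydroxy-10-iodo-14-norgermacra-1(10),4,11(13)-trien-9-one | C/C1=C\[C@@H](O[Si](C)(C)C(C)(C)C)[C@H](C(=C)CO[Si](C)(C)C(C)(C)C)[C@@H](O)C(=O)/C(I)=C\CC1 | intermediate
18 | (E)-2-methylbut-2-en-1-ol | C/C=C(\C)CO | starting material
19 | [(2R,3R)-2,3-dimethyloxiran-2-yl]methanol | OC[C@@]1(C)O[C@@H]1C | intermediate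
20 | (2S,3R)-2,3-dimethyloxirane-2-carboxylic acid | OC(=O)[C@@]1(C)O[C@@H]1C | intermediate
21 | C8 alkoxy(triphenyl)phosphonium salt of 17 with the carboxylate of 20 | C/C1=C\[C@@H](O[Si](C)(C)C(C)(C)C)[C@H](C(=C)CO[Si](C)(C)C(C)(C)C)[C@@H](O[P+](c2ccccc2)(c2ccccc2)c2ccccc2)C(=O)/C(I)=C\CC1.[O-]C(=O)[C@@]1(C)O[C@@H]1C | intermediate
22 | (4E)-6α,12-bis(tert-butyldimethylsilyloxy)-8β-[(2S,3R)-2,3-dimethyloxirane-2-carbonyloxy]-10-iodo-14-norgermacra-1(10),4,11(13)-trien-9-one | C/C1=C\[C@@H](O[Si](C)(C)C(C)(C)C)[C@H](C(=C)CO[Si](C)(C)C(C)(C)C)[C@H](OC(=O)[C@@]2(C)O[C@@H]2C)C(=O)/C(I)=C\CC1 | intermediate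
23 | (4E)-8β-[(2S,3R)-2,3-dimethyloxirane-2-carbonyloxy]-6α,12-dihydroxy-10-iodo-14-norgermacra-1(10),4,11(13)-trien-9-one | C/C1=C\[C@@H](O)[C@H](C(=C)CO)[C@H](OC(=O)[C@@]2(C)O[C@@H]2C)C(=O)/C(I)=C\CC1 | intermediate
24 | 12-aldehyde of 23 (6α-hydroxy enal) | C/C1=C\[C@@H](O)[C@H](C(=C)C=O)[C@H](OC(=O)[C@@]2(C)O[C@@H]2C)C(=O)/C(I)=C\CC1 | intermediate
25 | 12,6α-lactol (anomeric mixture at C12) | C/C1=C\[C@H]2OC(O)C(=C)[C@@H]2[C@H](OC(=O)[C@@]3(C)O[C@@H]3C)C(=O)/C(I)=C\CC1 | intermediate
26 | (4E)-8β-[(2S,3R)-2,3-dimethyloxirane-2-carbonyloxy]-10-iodo-9-oxo-14-norgermacra-1(10),4,11(13)-trien-12,6α-olide | C/C1=C\[C@H]2OC(=O)C(=C)[C@@H]2[C@H](OC(=O)[C@@]3(C)O[C@@H]3C)C(=O)/C(I)=C\CC1 | intermediate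
27 | (4E)-8β-[(2S,3R)-2,3-dimethyloxirane-2-carbonyloxy]-9β-hydroxy-10-iodo-14-norgermacra-1(10),4,11(13)-trien-12,6α-olide | C/C1=C\[C@H]2OC(=O)C(=C)[C@@H]2[C@H](OC(=O)[C@@]3(C)O[C@@H]3C)[C@H](O)/C(I)=C\CC1 | intermediate
28 | methyl (4E)-8β-[(2S,3R)-2,3-dimethyloxirane-2-carbonyloxy]-9β-hydroxy-12-oxo-12,6α-epoxygermacra-1(10),4,11(13)-trien-14-oate | C/C1=C\[C@H]2OC(=O)C(=C)[C@@H]2[C@H](OC(=O)[C@@]3(C)O[C@@H]3C)[C@H](O)/C(C(=O)OC)=C\CC1 | intermediate
29 | methyl (4R,5R,6S,7R,8S,9R)-8-[(2S,3R)-2,3-dimethyloxirane-2-carbonyloxy]-4,5-epoxy-9-hydroxy-12-oxo-12,6-epoxygermacra-1(10),11(13)-dien-14-oate (CNP0262846.1) | C=C1C(=O)O[C@H]2[C@H]1[C@H](OC(=O)[C@@]1(C)O[C@@H]1C)[C@H](O)/C(C(=O)OC)=C\CC[C@@]1(C)O[C@H]21 | target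

## Step count and least certain steps

Total: 18 steps. Longest linear sequence: 14 steps (steps 1–6, 9, 10, 13–18); steps 7–8 and 11–12 are side branches.

**Step 10 (key step).** The strongly basic tertiary alkoxide sits in a crowded, triply allylic setting. The [3,3] shift may be diverted into a boat-type shift through the ring C1=C10 bond, into heterolytic C4–C9 cleavage, or into silyl transfer from the enol ether to oxygen. Fallback (neutral thermal path): from 14, silylation (TMSOTf, 2,6-lutidine) gives the trimethylsilyl ether F1. Thermolysis (o-dichlorobenzene, 200 °C) should effect the siloxy-Cope shift through the same chair to the ring-expanded trimethylsilyl enol ether F2. Rubottom oxidation (dimethyldioxirane, −78 °C, mild acid work-up) returns to 17.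

**Step 9.** Facial selectivity of the addition to the α-quaternary ketone may be poor, because methyl and the flat silyloxyvinyl group differ little in size. Iodine–metal exchange at C10 is a second risk. Fallback (two-stage introduction with a slim, linear nucleophile): from 9, Sonogashira coupling with ethynyltrimethylsilane gives the silyl enyne F3. Methyllithium cleaves its C–Si bond to the lithium acetylide F4, which adds to 7 to give the propargylic alcohol F5. Hydroxyl-directed trans-hydroalumination with NaAlH2(OCH2CH2OCH3)2 returns to 14.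

**Step 6.** The silylation may give an E/Z mixture under kinetic control, or may silylate the ketone oxygen to a dienol ether. Fallback (thermodynamic control): from 6, the mixture containing the Z enol ether F6 is equilibrated by reversible thiyl-radical addition (PhSSPh, hν, benzene) toward the E isomer, which is favoured by the quaternary neighbour, returning to 7.

**Step 13.** The activated C8 oxygen may eliminate toward C7, the ester may form with partial retention through an acyloxyphosphonium path, or the acidic C8–H may epimerise. If step 10 hydroxylates the other enolate face, acylation with retention (Yamaguchi conditions) would be used instead of inversion. Fallback (bromide displacement): from 14, the enolate 16 is generated as in step 10 and trapped with N-bromosuccinimide to give the 8α-bromo ketone F7. The caesium carboxylate F8 (from 20 and Cs2CO3) displaces bromide with inversion in DMF, returning to 22.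

**Step 16.** Reagent control may be overridden by the ring (mismatched pair), or the branched C8 side may not be read as the small group, leading to hydride delivery to the wrong face. Fallback (substrate control plus inversion): from 26, Luche reduction (NaBH4, CeCl3, MeOH, −78 °C); if it gives the 9α alcohol F9, Mitsunobu inversion with formic acid gives the 9β formate F10, and KHCO3 in MeOH at 0 °C cleaves only the formate, returning to 27.

**Step 18.** The trans alkene may react through its flipped conformer and be attacked on the wrong face. Fallback (halohydrin route, which delivers the epoxide oxygen to the face opposite to direct epoxidation): from 28, N-bromosuccinimide in aqueous acetone gives the bromohydrin F11 (bromine on the exposed face at C5, water anti at C4). K2CO3 closes the epoxide with inversion at C5, returning to 29.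

## Further compounds

F1 | step 10 | trimethylsilyl ether of 14 | IC1=CCC[C@@](C)(/C=C/O[Si](C)(C)C(C)(C)C)[C@]1(O[Si](C)(C)C)/C=C/C(=C)CO[Si](C)(C)C(C)(C)C
F2 | step 10 | ring-expanded trimethylsilyl enol ether (4E,8Z; ring-cis C1=C10) | C/C1=C\[C@@H](O[Si](C)(C)C(C)(C)C)[C@H](C(=C)CO[Si](C)(C)C(C)(C)C)/C=C(O[Si](C)(C)C)/C(I)=C\CC1
F3 | step 9 | tert-butyldimethyl{[2-methylidene-4-(trimethylsilyl)but-3-yn-1-yl]oxy}silane | C=C(CO[Si](C)(C)C(C)(C)C)C#C[Si](C)(C)C
F4 | step 9 | lithium acetylide of 2-methylidenebut-3-yn-1-yl tert-butyldimethylsilyl ether | [Li]C#CC(=C)CO[Si](C)(C)C(C)(C)C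
F5 | step 9 | (1S,6S)-propargylic alcohol (alkyne analogue of 14) | IC1=CCC[C@@](C)(/C=C/O[Si](C)(C)C(C)(C)C)[C@]1(O)C#CC(=C)CO[Si](C)(C)C(C)(C)C
F6 | step 6 | (6S)-6-[(Z)-2-(tert-butyldimethylsilyloxy)ethenyl]-2-iodo-6-methylcyclohex-2-en-1-one | O=C1C(I)=CCC[C@@]1(C)/C=C\O[Si](C)(C)C(C)(C)C
F7 | step 13 | 8α-bromo analogue of 17 | C/C1=C\[C@@H](O[Si](C)(C)C(C)(C)C)[C@H](C(=C)CO[Si](C)(C)C(C)(C)C)[C@@H](Br)C(=O)/C(I)=C\CC1
F8 | step 13 | caesium (2S,3R)-2,3-dimethyloxirane-2-carboxylate | [Cs+].[O-]C(=O)[C@@]1(C)O[C@@H]1C
F9 | step 16 | 9α-hydroxy epimer of 27 | C/C1=C\[C@H]2OC(=O)C(=C)[C@@H]2[C@H](OC(=O)[C@@]3(C)O[C@@H]3C)[C@@H](O)/C(I)=C\CC1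
F10 | step 16 | 9β-formate of 27 | C/C1=C\[C@H]2OC(=O)C(=C)[C@@H]2[C@H](OC(=O)[C@@]3(C)O[C@@H]3C)[C@H](OC=O)/C(I)=C\CC1
F11 | step 18 | 5-bromo-4-hydroxy bromohydrin of 28 | C[C@]1(O)[C@@H](Br)[C@H]2OC(=O)C(=C)[C@@H]2[C@H](OC(=O)[C@@]3(C)O[C@@H]3C)[C@H](O)/C(C(=O)OC)=C\CC1
A1 | alternative 1 | seco enal–allylic bromide (8,9-bis-silyl ether) | O=C/C=C(\C)CC/C=C(/C(=O)OC)[C@@H](O[Si](C)(C)C(C)(C)C)[C@@H](O[Si](C)(C)C(C)(C)C)/C=C(\CBr)C(=O)OC
A2 | alternative 1 | macrocyclic lactone 8,9-bis-silyl ether | C/C1=C\[C@H]2OC(=O)C(=C)[C@@H]2[C@H](O[Si](C)(C)C(C)(C)C)[C@H](O[Si](C)(C)C(C)(C)C)/C(C(=O)OC)=C\CC1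
A3 | alternative 2 | lactone-bearing (Z)-α-iodoenoate aldehyde | O=C[C@@H](O[Si](C)(C)C(C)(C)C)[C@H]1C(=C)C(=O)O[C@@H]1/C=C(\C)CC/C=C(\I)C(=O)OC
A4 | alternative 2 | macrocyclic carbinol (C9 epimers) | C/C1=C\[C@H]2OC(=O)C(=C)[C@@H]2[C@H](O[Si](C)(C)C(C)(C)C)C(O)/C(C(=O)OC)=C\CC1
A5 | alternative 3 | trans-decalin hydroxy mesylate | IC1=CCC[C@@]2(C)[C@H](OS(C)(=O)=O)[C@@H](O[Si](C)(C)C(C)(C)C)[C@H](C(=C)CO[Si](C)(C)C(C)(C)C)[C@H](O[Si](C)(C)C(C)(C)C)[C@]12O
A6 | alternative 3 | cyclodecadienone from fragmentation | C/C1=C\[C@@H](O[Si](C)(C)C(C)(C)C)[C@H](C(=C)CO[Si](C)(C)C(C)(C)C)[C@H](O[Si](C)(C)C(C)(C)C)C(=O)/C(I)=C\CC1
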